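## Structural features

The target is a flavone: benzene ring A is fused to the 4-pyranone ring C (a 4H-chromen-4-one), and the 4-hydroxyphenyl ring B is attached to C2 by a single C–C bond. Every position of the bicycle is substituted: OMe at C3 on ring C, and OH at C5, OMe at C6, OH at C7 and OMe at C8 on ring A. There is no stereocentre, so no neighbouring stereocentres have to be related; the problem is purely one of regiochemistry and of telling three methyl ethers from three free phenols. The fragile parts are the electron-rich, oxidation-prone ring A, the 5-OH hydrogen-bonded to the C4 carbonyl, and the pyranone, whose C2 can be attacked by hard nucleophiles with ring opening. The real difficulty is the alternating OH/OMe/OH/OMe array on ring A together with the 3-methoxy group, because phloroglucinol-based flavone syntheses normally leave C6 and C8 as C–H. Two features make it tractable. Read from C4a, ring A is mirror-symmetric (oxygen at C5 and C8a, OMe at C6 and C8, oxygen at C7). The C4 carbonyl carbon has only two carbon neighbours, C4a of ring A and C3 of the C3=C2–aryl unit, and no other substituent. The key step uses both: C4 arrives as carbon monoxide between a symmetric aryl iodide (future C4a) and an arylacetylene (future C3, C2 and ring B), and either of two equivalent ortho oxygens then closes ring C.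

## Logic of the disconnections

18 to 17: the three phenolic O–H groups (C5, C7, C4') are traced back to O–CH2Ph bonds. Benzyl is chosen because it comes off under neutral conditions in one operation and leaves the three methyl ethers alone, so the OH/OMe pattern of 18 is stored in 17 as benzyl versus methyl. The forward step must cleave three benzyl ethers without reducing the C2=C3 bond or the C4 carbonyl.

17 to 16: the C3 O–CH3 bond is cut. 16 has a single free hydroxyl, so the alkylation has no selectivity question. The forward step is a plain O-methylation of an acidic enol.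

16 to 13: the C3–O bond is cut. The alkyne-derived C3 enters the skeleton as C–H, and in 13 this is the only C–H on the bicyclic core and the most acidic sp2 C–H of the molecule. The forward step needs a clean C3 metalation, which is why every phenol of 13 must be capped.

13 to 12: the benzyl–oxygen bonds at C5 and C7 are cut. This costs one step but puts all three phenols under the same protecting group, so a single final operation frees them. The forward step must also alkylate the chelated 5-OH.

12 to 7, 8 and 9: three bonds are cut at once, C4a–C4, C4–C3 and O1–C2. This removes ring C and the link to ring B and leaves a monocyclic, mirror-symmetric aryl iodide 7, a purchased alkyne 8 and 9. The forward step must carbonylate before it alkynylates, must close six-membered and not five-membered, and must release the phenols of 7 in the same flask.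

7 to 5 through 6: the C–I bond and three acyl–oxygen bonds are cut. 5 has one ring C–H only, so the iodine can go nowhere else, and the acetates turn the labile 6 into a storable substrate that is also the activated form needed in the annulation. The forward step must iodinate without oxidising a very electron-rich triol.

5 to 4: three O–benzyl bonds are cut. The three oxygens that come with the starting arene must stay distinguishable from the two methoxy oxygens, and benzyl survives both the bromination and hot methoxide. The forward hydrogenolysis has to come before the iodine is installed.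

4 to 3: the two aryl C–OMe bonds are cut, so both methoxy groups enter as a nucleophile in one operation. This reduces the penta-oxygenated ring to a dibromide of a tri-oxygenated ring. The forward step is a double copper-mediated substitution at hindered, electron-rich positions and must not lose bromine by reduction.

3 to 2: two C–Br bonds are cut. The three ring C–H of 2 are equivalent, so any two give the same dibromide, and the third is kept for the later iodination. The forward step has to stop at two bromines.

2 to 1: the three benzyl ethers are traced back to the acetates of commercial 1. The acetates release phenoxide gradually, which favours O- over C-benzylation. The forward step is a one-pot deacylation and etherification.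

## Other disconnections considered

Alternative 1: The cut is at the C6–O and C8–O bonds of the two ring-A methoxy groups, made last on an intact flavonol skeleton. Commercial kaempferol A1 would be benzylated at O7 and O4', methylated at O3 and brominated at C6 and C8 to give 7-(benzyloxy)-2-[4-(benzyloxy)phenyl]-6,8-dibromo-5-hydroxy-3-methoxy-4H-chromen-4-one A2. Heating A2 with excess NaOMe and catalytic CuBr, a monovalent copper salt, in DMF/MeOH would exchange both bromides and give 7-(benzyloxy)-2-[4-(benzyloxy)phenyl]-5-hydroxy-3,6,8-trimethoxy-4H-chromen-4-one A3; hydrogenolysis would then give the target.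
- In its favour: the whole carbon skeleton and the C3 oxygen are bought, no ring is built, and no C3 oxidation is needed. At about five steps it is clearly the better plan on step economy.
- Against it: the four hydroxyls of A1 are told apart only by their acidity, so partial benzylation and 3-O-methylation are likely to give mixtures. The methoxylation also runs above 100 °C on a base-sensitive pyranone that carries a free, chelated 5-OH, where ring opening at C2 and reductive loss of bromine to mono-methoxy products are plausible.
- Comparison: the copper chemistry is the same reaction type as step 3 of the chosen route and carries the same intrinsic risk, so the two plans are equal on that point. The chosen route runs it early on a plain benzene with no heterocycle and fixes regiochemistry by symmetry instead of by graded acidity, and pays for this with twice the number of steps.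

Alternative 2: The cut is through ring A, at C8–C8a and C4a–C5, so that ring A is grown onto a preformed ring C. 2-[4-(Benzyloxy)phenyl]-5-bromo-3-methoxy-4H-pyran-4-one A5 would be lithiated by halogen–metal exchange and added to 3-tert-butoxy-4-methoxycyclobut-3-ene-1,2-dione A4 to give the 4-hydroxycyclobutenone A6. Heating A6 in toluene should open the four-membered ring to a dienylketene, which closes by 6π electrocyclisation onto C6 of the pyranone (the C8–C8a bond) and tautomerises to the hydroquinone 2-[4-(benzyloxy)phenyl]-7-tert-butoxy-5,8-dihydroxy-3,6-dimethoxy-4H-chromen-4-one A7. Selective methylation of the non-chelated 8-OH, acid cleavage of the tert-butyl ether and hydrogenolysis would finish the synthesis.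
- In its favour: the 3-methoxy group is present from the start, so no late C3 oxidation is needed, which is better than the chosen plan. Each ring-A oxygen arrives individually differentiated, so the method does not depend on symmetry and would also reach unsymmetrical analogues. The key step is a neutral thermal rearrangement.
- Against it: the addition to A4 must take place at one of two similar carbonyls, and only the bulk of the tert-butoxy group biases it; the wrong regiochemistry would exchange the C6 and C7 substituents. A5 needs its own multistep preparation. A7 is a para-hydroquinone that should oxidise easily to the quinone. Three different unmasking or alkylation events follow the key step.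
- Comparison: structurally more general and mechanistically elegant, but with more selectivity questions than the chosen route, where symmetry answers them, and probably not shorter than ten steps once A4 and A5 are made.

Alternative 3: The cut is at C4–C4a and O1–C2, the same side of ring C as in the chosen plan, but with a three-carbon partner that already contains C2, C3, C4 and the 3-methoxy group. Triol 5 and ethyl 3-[4-(benzyloxy)phenyl]-2-methoxy-3-oxopropanoate A8 would be fused without solvent at roughly 250 °C. Loss of ethanol should give an acylketene that acylates the single ring C–H of 5 (or an oxygen, followed by acyl migration), and cyclodehydration would give 2-[4-(benzyloxy)phenyl]-5,7-dihydroxy-3,6,8-trimethoxy-4H-chromen-4-one A9. One hydrogenolysis would then give the target.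
- In its favour: it shares 5 with the chosen route, uses the same symmetry argument, needs no palladium, no carbon monoxide, no C3 oxidation and no protecting-group changes on ring A, and would save about four steps. On step economy it is the better plan.
- Against it: the melt at 250 °C exposes an air-sensitive triol and a benzyl ether to harsh conditions, thermal condensations of this kind tend to be inefficient, and closure in the other sense to a 4-aryl-3-methoxycoumarin is a possible competitor.
- Comparison: the chosen route forms the same ring under mild, catalyst-controlled conditions and reaches C3 oxygenation by a predictable metalation, at the price of the extra steps.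

Key step: step 6

Remark on the chemistry: 1 is taken as the commercial peracetate of phloroglucinol, so the free triphenol, which is prone to C-alkylation, is never handled in the benzylation.

## Route

Step 1
Reactants: 1 benzene-1,3,5-triyl triacetate (phloroglucinol triacetate)
Product: 2 1,3,5-tris(benzyloxy)benzene
Conditions: NaH, BnCl, DMF, 0 °C; then H2O (3 equiv, slow addition), 0 °C → rt
Reagents that add atoms: benzyl chloride, ClCc1ccccc1
Why: One-pot deacetylation and Williamson etherification; hydroxide formed slowly from NaH and water cleaves the aryl acetates and each phenoxide is benzylated as it appears, which should keep C-benzylation of the phloroglucinol nucleus low.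

Step 2
Reactants: 2 1,3,5-tris(benzyloxy)benzene
Product: 3 1,3,5-tris(benzyloxy)-2,4-dibromobenzene
Conditions: NBS (2.05 equiv), MeCN/CH2Cl2, 0 °C → rt, dark
Reagents that add atoms: N-bromosuccinimide, O=C1CCC(=O)N1Br
Why: Electrophilic aromatic bromination of a ring in which each C–H is ortho/para to three alkoxy groups; the three positions are equivalent, and each bromine deactivates and shields the ring, so stoichiometry should stop the reaction at the dibromide.

Step 3
Reactants: 3 1,3,5-tris(benzyloxy)-2,4-dibromobenzene
Product: 4 1,3,5-tris(benzyloxy)-2,4-dimethoxybenzene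
Conditions: NaOMe/MeOH (excess), CuBr (20 mol %), DMF, 110 °C
Reagents that add atoms: sodium methoxide, C[O-].[Na+]
Why: Ullmann-type copper-catalysed methoxylation of aryl bromides, a reaction class that accepts electron-rich bromides flanked by two alkoxy groups; benzyl aryl ethers are inert to methoxide.

Step 4
Reactants: 4 1,3,5-tris(benzyloxy)-2,4-dimethoxybenzene
Product: 5 2,4-dimethoxybenzene-1,3,5-triol
Conditions: H2 (1 atm), 10% Pd/C, EtOAc/MeOH, rt; handled under argon
Reagents that add atoms: none
Why: Hydrogenolysis of benzyl aryl ethers; the methyl ethers and the ring are untouched, and it is done before any halogen is on the ring.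

Step 5
Reactants: 5 2,4-dimethoxybenzene-1,3,5-triol
Product: 7 2-iodo-4,6-dimethoxybenzene-1,3,5-triyl triacetate, via iodo triol 6 (not isolated)
Conditions: NIS (1.0 equiv), MeCN, 0 °C, dark; then Ac2O, pyridine, DMAP (cat.), 0 °C → rt
Reagents that add atoms: N-iodosuccinimide, O=C1CCC(=O)N1I; acetic anhydride, CC(=O)OC(C)=O
Why: Electrophilic iodination at the only ring C–H, which is ortho/para to three hydroxyls; the hydroxyls are mutually meta, so no quinone can form directly, and immediate peracetylation traps the light- and air-sensitive iodo triol as a stable ester.

Step 6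
Reactants: 7 2-iodo-4,6-dimethoxybenzene-1,3,5-triyl triacetate; 8 1-(benzyloxy)-4-ethynylbenzene; 9 carbon monoxide
Product: 12 2-[4-(benzyloxy)phenyl]-5,7-dihydroxy-6,8-dimethoxy-4H-chromen-4-one, via ynone triacetate 10 (not isolated), via enaminone 11 (not isolated)
Conditions: CO (balloon), PdCl2(PPh3)2 (5 mol %), dppp (5 mol %), thiourea (5 mol %), Et2NH/DMF, 45 °C
Reagents that add atoms: none
Why: Zerovalent palladium, formed from PdCl2(PPh3)2 by the amine and the alkyne, should insert into the C–I bond of 7; migratory insertion of 9 gives an aroylpalladium iodide, which takes up the amine-deprotonated alkyne 8 and reductively eliminates to the ynone 10. Diethylamine then aminolyses the three aryl acetates and adds to the ynone to give the vinylogous amide 11. The phenoxide ortho to the ketone attacks the amine-bearing carbon of 11 and diethylamine is expelled, so ring C closes by a 6-endo-trig oxa-Michael addition–elimination that forms O1–C2. The closest known reaction type is the palladium-catalysed carbonylative annulation of ortho-iodophenols or their acetates with terminal alkynes in a secondary amine, a copper-free carbonylative Sonogashira coupling followed by cyclisation. No stereocentre is created. Carbonylation must precede alkynylation; this is helped by the absence of a copper acetylide and by fast CO uptake at a hindered, electron-rich arylpalladium centre, and direct coupling would end in a benzofuran. Six-membered closure must beat 5-exo closure to the aurone; the enaminone secures this because only its amine-bearing carbon is electrophilic. The choice between the two oxygens flanking the iodine does not arise, since 7 has a mirror plane through the C–I bond; the third acetate, para to the new ketone, emerges as the 7-OH.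

Step 7
Reactants: 12 2-[4-(benzyloxy)phenyl]-5,7-dihydroxy-6,8-dimethoxy-4H-chromen-4-one
Product: 13 5,7-bis(benzyloxy)-2-[4-(benzyloxy)phenyl]-6,8-dimethoxy-4H-chromen-4-one
Conditions: BnBr (3 equiv), K2CO3, DMF, 60 °C
Reagents that add atoms: benzyl bromide, BrCc1ccccc1
Why: Williamson etherification; the acidic 7-OH reacts first and the hydrogen-bonded 5-OH follows in warm DMF with excess halide, while ring A has no free carbon for C-alkylation.

Step 8
Reactants: 13 5,7-bis(benzyloxy)-2-[4-(benzyloxy)phenyl]-6,8-dimethoxy-4H-chromen-4-one
Product: 16 5,7-bis(benzyloxy)-2-[4-(benzyloxy)phenyl]-3-hydroxy-6,8-dimethoxy-4H-chromen-4-one, via 3-lithioflavone 14 (not isolated), via flavon-3-yl boronate 15 (not isolated)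
Conditions: LiN(iPr)2, THF, −78 °C; B(OMe)3, −78 °C → 0 °C; then AcOH, 30% H2O2, 0 °C → rt
Reagents that add atoms: hydrogen peroxide, OO
Why: Vinylic lithiation at C3, the only C–H on the core and the one acidified by the adjacent C4 carbonyl and O1, followed by borate trapping and oxidative carbon-to-oxygen migration of the boronate; this lithiation–borylation–oxidation is an established way from fully O-protected flavones to flavonols.

Step 9
Reactants: 16 5,7-bis(benzyloxy)-2-[4-(benzyloxy)phenyl]-3-hydroxy-6,8-dimethoxy-4H-chromen-4-one
Product: 17 5,7-bis(benzyloxy)-2-[4-(benzyloxy)phenyl]-3,6,8-trimethoxy-4H-chromen-4-one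
Conditions: MeI, K2CO3, acetone, reflux
Reagents that add atoms: iodomethane, CI
Why: Williamson O-methylation of the acidic enolic 3-OH, the only free hydroxyl in 16.

Step 10
Reactants: 17 5,7-bis(benzyloxy)-2-[4-(benzyloxy)phenyl]-3,6,8-trimethoxy-4H-chromen-4-one
Product: 18 5,7-dihydroxy-2-(4-hydroxyphenyl)-3,6,8-trimethoxy-4H-chromen-4-one
Conditions: H2 (1 atm), 10% Pd/C, EtOAc/MeOH, rt, stopped after uptake of 3 equiv
Reagents that add atoms: none
Why: Global hydrogenolysis of three benzyl aryl ethers; the tetrasubstituted C2=C3 bond of the vinylogous ester and the methyl ethers should survive at atmospheric pressure.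

## Compound list

1 | benzene-1,3,5-triyl triacetate | CC(=O)Oc1cc(OC(C)=O)cc(OC(C)=O)c1 | starting material
2 | 1,3,5-tris(benzyloxy)benzene | c1ccc(COc2cc(OCc3ccccc3)cc(OCc3ccccc3)c2)cc1 | intermediate
3 | 1,3,5-tris(benzyloxy)-2,4-dibromobenzene | Brc1c(OCc2ccccc2)cc(OCc2ccccc2)c(Br)c1OCc1ccccc1 | intermediate
4 | 1,3,5-tris(benzyloxy)-2,4-dimethoxybenzene | COc1c(OCc2ccccc2)cc(OCc2ccccc2)c(OC)c1OCc1ccccc1 | intermediate
5 | 2,4-dimethoxybenzene-1,3,5-triol | COc1c(O)cc(O)c(OC)c1O | intermediate
6 | 2-iodo-4,6-dimethoxybenzene-1,3,5-triol | COc1c(O)c(I)c(O)c(OC)c1O | intermediate (not isolated)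
7 | 2-iodo-4,6-dimethoxybenzene-1,3,5-triyl triacetate | COc1c(OC(C)=O)c(I)c(OC(C)=O)c(OC)c1OC(C)=O | intermediate
8 | 1-(benzyloxy)-4-ethynylbenzene | C#Cc1ccc(OCc2ccccc2)cc1 | starting material
9 | carbon monoxide | [C-]#[O+] | starting material
10 | 2-{3-[4-(benzyloxy)phenyl]prop-2-ynoyl}-4,6-dimethoxybenzene-1,3,5-triyl triacetate | COc1c(OC(C)=O)c(C(=O)C#Cc2ccc(OCc3ccccc3)cc2)c(OC(C)=O)c(OC)c1OC(C)=O | intermediate (not isolated)
11 | (2E)-3-[4-(benzyloxy)phenyl]-3-(diethylamino)-1-(2,4,6-trihydroxy-3,5-dimethoxyphenyl)prop-2-en-1-one | CCN(CC)/C(=C/C(=O)c1c(O)c(OC)c(O)c(OC)c1O)c1ccc(OCc2ccccc2)cc1 | intermediate (not isolated)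
12 | 2-[4-(benzyloxy)phenyl]-5,7-dihydroxy-6,8-dimethoxy-4H-chromen-4-one | COc1c(O)c(OC)c2oc(-c3ccc(OCc4ccccc4)cc3)cc(=O)c2c1O | intermediate
13 | 5,7-bis(benzyloxy)-2-[4-(benzyloxy)phenyl]-6,8-dimethoxy-4H-chromen-4-one | COc1c(OCc2ccccc2)c(OC)c2oc(-c3ccc(OCc4ccccc4)cc3)cc(=O)c2c1OCc1ccccc1 | intermediate
14 | {5,7-bis(benzyloxy)-2-[4-(benzyloxy)phenyl]-6,8-dimethoxy-4-oxo-4H-chromen-3-yl}lithium | [Li]c1c(-c2ccc(OCc3ccccc3)cc2)oc2c(OC)c(OCc3ccccc3)c(OC)c(OCc3ccccc3)c2c1=O | intermediate (not isolated)
15 | dimethyl {5,7-bis(benzyloxy)-2-[4-(benzyloxy)phenyl]-6,8-dimethoxy-4-oxo-4H-chromen-3-yl}boronate | COB(OC)c1c(-c2ccc(OCc3ccccc3)cc2)oc2c(OC)c(OCc3ccccc3)c(OC)c(OCc3ccccc3)c2c1=O | intermediate (not isolated)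
16 | 5,7-bis(benzyloxy)-2-[4-(benzyloxy)phenyl]-3-hydroxy-6,8-dimethoxy-4H-chromen-4-one | COc1c(OCc2ccccc2)c(OC)c2oc(-c3ccc(OCc4ccccc4)cc3)c(O)c(=O)c2c1OCc1ccccc1 | intermediate
17 | 5,7-bis(benzyloxy)-2-[4-(benzyloxy)phenyl]-3,6,8-trimethoxy-4H-chromen-4-one | COc1c(OCc2ccccc2)c(OC)c2oc(-c3ccc(OCc4ccccc4)cc3)c(OC)c(=O)c2c1OCc1ccccc1 | intermediate
18 | 5,7-dihydroxy-2-(4-hydroxyphenyl)-3,6,8-trimethoxy-4H-chromen-4-one | COc1c(O)c(OC)c2oc(-c3ccc(O)cc3)c(OC)c(=O)c2c1O | target

## Step count and risks

Total step count: 10. Longest linear sequence: 10 steps (1 to 18); 8 and 9 are purchased and enter at step 6.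

Least certain steps:

Step 6 (key step). The most likely failures are slow oxidative addition into a C–I bond flanked by two acyloxy groups on an electron-rich ring, early aminolysis of the acetates followed by reductive loss of iodine from the free phenoxide, and alkynylation without CO uptake, which would lead on to a benzofuran. Fallback, from 5 back to 12: Houben–Hoesch acylation of 5 (MeCN, ZnCl2, HCl gas, Et2O, 0 °C; then hot water) at its only ring C–H should give 1-(2,4,6-trihydroxy-3,5-dimethoxyphenyl)ethan-1-one F1. Treatment of F1 with excess LiN(SiMe3)2 in THF at −78 °C and one equivalent of 4-(benzyloxy)benzoyl chloride should acylate the ketone enolate of the polyanion to give 1-[4-(benzyloxy)phenyl]-3-(2,4,6-trihydroxy-3,5-dimethoxyphenyl)propane-1,3-dione F2. Cyclodehydration of F2 (cat. p-TsOH, toluene, 80 °C) closes ring C and gives 12. C4 then comes from the acetyl group instead of from 9, and symmetry again removes the regiochemical question.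

Step 3. The second substitution may stall at the hindered position, and reductive loss of bromine may compete with C–O bond formation, leaving a C–H where a methoxy group is needed. Fallback, from 3 back to 4, replacing copper substitution by boron oxidation: bromine–lithium exchange on 3 (n-BuLi, 1 equiv, THF, −78 °C), B(OMe)3, then H2O2/NaOH should give 2,4,6-tris(benzyloxy)-3-bromophenol F3. Methylation of F3 (MeI, K2CO3, acetone) gives 1,3,5-tris(benzyloxy)-2-bromo-4-methoxybenzene F4. A second exchange–borylation–oxidation on F4 gives 2,4,6-tris(benzyloxy)-3-methoxyphenol F5, and methylation of F5 under the same conditions gives 4.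

Step 8. The amide base may add to C2 and open the pyranone, or remove a benzylic proton of a benzyl ether, which would start a Wittig-type rearrangement; the boronate may also lose boron by protonation before it is oxidised, returning 13. Fallback, from 13 back to 16, by electrophilic oxidation in place of carbanion chemistry: dimethyldioxirane (acetone/CH2Cl2, 0 °C) should epoxidise the electron-rich C2=C3 enol ether to the racemic cis-fused 2,3-epoxide of 13, 4,6-bis(benzyloxy)-1a-[4-(benzyloxy)phenyl]-3,5-dimethoxy-1a,7a-dihydro-7H-oxireno[2,3-b]chromen-7-one F6. A trace of p-TsOH in CH2Cl2 should then open the epoxide at C2 and, after loss of the C3 proton, give 16.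

Step 5. The iodinating agent may oxidise the very electron-rich triol by electron transfer instead of substituting it, and the iodo triol may lose iodine by ipso protonation before it is acylated. Fallback, from 4 back to 7, with iodination moved to the protected stage: NIS with a trace of CF3CO2H in MeCN should iodinate the single ring C–H of 4 to give 1,3,5-tris(benzyloxy)-2-iodo-4,6-dimethoxybenzene F7. BCl3 with pentamethylbenzene as benzyl-cation scavenger (CH2Cl2, −78 °C) should remove the three benzyl groups from F7 without touching the C–I bond or the methyl ethers, giving 6, which is acetylated in the same flask (Ac2O, pyridine) to 7.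

## Further compounds

F1 | step 6 | 1-(2,4,6-trihydroxy-3,5-dimethoxyphenyl)ethan-1-one | COc1c(O)c(OC)c(O)c(C(C)=O)c1O
F2 | step 6 | 1-[4-(benzyloxy)phenyl]-3-(2,4,6-trihydroxy-3,5-dimethoxyphenyl)propane-1,3-dione | COc1c(O)c(OC)c(O)c(C(=O)CC(=O)c2ccc(OCc3ccccc3)cc2)c1O
F3 | step 3 | 2,4,6-tris(benzyloxy)-3-bromophenol | Oc1c(OCc2ccccc2)c(Br)c(OCc2ccccc2)cc1OCc1ccccc1
F4 | step 3 | 1,3,5-tris(benzyloxy)-2-bromo-4-methoxybenzene | COc1c(OCc2ccccc2)c(Br)c(OCc2ccccc2)cc1OCc1ccccc1
F5 | step 3 | 2,4,6-tris(benzyloxy)-3-methoxyphenol | COc1c(OCc2ccccc2)c(O)c(OCc2ccccc2)cc1OCc1ccccc1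
F6 | step 8 | 4,6-bis(benzyloxy)-1a-[4-(benzyloxy)phenyl]-3,5-dimethoxy-1a,7a-dihydro-7H-oxireno[2,3-b]chromen-7-one (racemate, cis-fused, one enantiomer drawn) | O=C1[C@H]2O[C@@]2(c2ccc(OCc3ccccc3)cc2)Oc2c(OC)c(OCc3ccccc3)c(OC)c(OCc3ccccc3)c21
F7 | step 5 | 1,3,5-tris(benzyloxy)-2-iodo-4,6-dimethoxybenzene | COc1c(OCc2ccccc2)c(I)c(OCc2ccccc2)c(OC)c1OCc1ccccc1
A1 | alternative 1 | kaempferol, 3,5,7-trihydroxy-2-(4-hydroxyphenyl)-4H-chromen-4-one | O=c1c(O)c(-c2ccc(O)cc2)oc2cc(O)cc(O)c12
A2 | alternative 1 | 7-(benzyloxy)-2-[4-(benzyloxy)phenyl]-6,8-dibromo-5-hydroxy-3-methoxy-4H-chromen-4-one | COc1c(-c2ccc(OCc3ccccc3)cc2)oc2c(Br)c(OCc3ccccc3)c(Br)c(O)c2c1=O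
A3 | alternative 1 | 7-(benzyloxy)-2-[4-(benzyloxy)phenyl]-5-hydroxy-3,6,8-trimethoxy-4H-chromen-4-one | COc1c(OCc2ccccc2)c(OC)c2oc(-c3ccc(OCc4ccccc4)cc3)c(OC)c(=O)c2c1O
A4 | alternative 2 | 3-tert-butoxy-4-methoxycyclobut-3-ene-1,2-dione | COC1=C(OC(C)(C)C)C(=O)C1=O
A5 | alternative 2 | 2-[4-(benzyloxy)phenyl]-5-bromo-3-methoxy-4H-pyran-4-one | COc1c(-c2ccc(OCc3ccccc3)cc2)occ(Br)c1=O
A6 | alternative 2 | 4-{6-[4-(benzyloxy)phenyl]-5-methoxy-4-oxo-4H-pyran-3-yl}-2-tert-butoxy-4-hydroxy-3-methoxycyclobut-2-en-1-one (racemate) | COC1=C(OC(C)(C)C)C(=O)C1(O)c1coc(-c2ccc(OCc3ccccc3)cc2)c(OC)c1=O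
A7 | alternative 2 | 2-[4-(benzyloxy)phenyl]-7-tert-butoxy-5,8-dihydroxy-3,6-dimethoxy-4H-chromen-4-one | COc1c(O)c2c(=O)c(OC)c(-c3ccc(OCc4ccccc4)cc3)oc2c(O)c1OC(C)(C)C
A8 | alternative 3 | ethyl 3-[4-(benzyloxy)phenyl]-2-methoxy-3-oxopropanoate (racemate) | CCOC(=O)C(OC)C(=O)c1ccc(OCc2ccccc2)cc1
A9 | alternative 3 | 2-[4-(benzyloxy)phenyl]-5,7-dihydroxy-3,6,8-trimethoxy-4H-chromen-4-one | COc1c(O)c(OC)c2oc(-c3ccc(OCc4ccccc4)cc3)c(OC)c(=O)c2c1O
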